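**Retrosynthetic overview**
1. 14 ⇒ 13: the C5–C6 ethano bridge of a 5,6-dihydroisoflavone is dehydrogenated last, so ring A becomes aromatic at the end.
2. 13 ⇒ 5 + 10: cut C4–C4a (enolate C-acylation) and O1–C2 (enol oxygen addition–elimination on a β-methoxy enone); together they close pyranone ring C.
3. Structural basis: ring A has three neighbouring oxygenated carbons, C8a (ring oxygen O1), C8 (OMe) and C7 (O-prenyl), next to plain CH at C5 and C6. These are C1, C2 and C3 of symmetric 2-methoxycyclohexane-1,3-dione 3; mono-O-prenylation turns one oxygen into the C7 ether and leaves the other as the ketone that becomes C8a–O1.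
4. 5 ⇒ 3 + 4 (Mitsunobu), 3 ⇒ 2 ⇒ 1 (diazo transfer, O–H insertion); 10 ⇒ 9 ⇒ 8 ⇒ 7 ⇒ 6 (formylation, O-methylation, saponification, CDI activation).
5. Ring order: ring B comes with 6 and the six carbons of ring A with 1; ring C is formed in step 8; ring A is aromatised in step 9.

Key step: step 8

Remark: the target is achiral and has no stereogenic double bond; 3 and 7 are written as their dominant enol tautomers, and the enol ether geometry of 8, 9, 10 and 12 is lost on ring closure.

**Step 1**
Reactants: 1 cyclohexane-1,3-dione
Product: 2 2-diazocyclohexane-1,3-dione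
Conditions: p-ABSA (1.05 equiv), Et3N (1.2 equiv), MeCN, 0 °C → rt
Reagents that add atoms: 4-acetamidobenzenesulfonyl azide (p-ABSA), CC(=O)Nc1ccc(cc1)S(=O)(=O)N=[N+]=[N-]
Why: Regitz diazo transfer, in which the enolate of the 1,3-dione attacks the terminal azide nitrogen and the triazene collapses to the 2-diazo-1,3-dione and the sulfonamide, a standard reaction of cyclic 1,3-diketones.

**Step 2**
Reactants: 2 2-diazocyclohexane-1,3-dione
Product: 3 3-hydroxy-2-methoxycyclohex-2-en-1-one (enol tautomer of 2-methoxycyclohexane-1,3-dione)
Conditions: Rh2(OAc)4 (1 mol%), MeOH/CH2Cl2, rt → 40 °C, slow addition of 2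
Reagents that add atoms: methanol, CO
Why: Rhodium carbenoid O–H insertion, in which the electrophilic carbenoid from the diazo dione is trapped by methanol as an oxonium ylide and a proton shift gives the 2-methoxy dione, the large excess of methanol outrunning Wolff ring contraction.

**Step 3**
Reactants: 3 3-hydroxy-2-methoxycyclohex-2-en-1-one; 4 3-methylbut-2-en-1-ol
Product: 5 2-methoxy-3-(3-methylbut-2-enyloxy)cyclohex-2-en-1-one
Conditions: PPh3, DIAD, THF, 0 °C → rt
Reagents that add atoms: none
Why: Mitsunobu reaction, in which the acidic enol (pKa about 5) protonates the betaine and its oxygen displaces triphenylphosphine oxide from the primary allylic alkoxyphosphonium ion by SN2, giving the O-alkylated vinylogous ester as a single regioisomer because 3 is symmetric, at a temperature far below that of a Claisen shift.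

**Step 4**
Reactants: 6 methyl (4-methoxyphenyl)acetate
Product: 7 methyl (Z)-3-hydroxy-2-(4-methoxyphenyl)prop-2-enoate (hydrogen-bonded enol of the 2-formyl ester)
Conditions: NaH (2.2 equiv), HCO2Me (5 equiv), THF, 0 °C → rt; cold 1 M HCl work-up
Reagents that add atoms: methyl formate, COC=O
Why: Crossed Claisen condensation (formylation), in which the ester enolate attacks the non-enolisable and most electrophilic ester, methyl formate, and the equilibrium is pulled over by formation of the stabilised sodium enolate of the formyl ester.

**Step 5**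
Reactants: 7 methyl (Z)-3-hydroxy-2-(4-methoxyphenyl)prop-2-enoate
Product: 8 methyl (E)-3-methoxy-2-(4-methoxyphenyl)prop-2-enoate
Conditions: Me2SO4 (1.2 equiv), K2CO3 (2 equiv), DMF, rt
Reagents that add atoms: dimethyl sulfate, COS(=O)(=O)OC
Why: O-alkylation of the potassium enolate by the hard electrophile dimethyl sulfate in a dipolar aprotic solvent, which should give mainly the E β-methoxyacrylate (methoxy trans to the ester), while either geometry would serve in step 8.

**Step 6**
Reactants: 8 methyl (E)-3-methoxy-2-(4-methoxyphenyl)prop-2-enoate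
Product: 9 (E)-3-methoxy-2-(4-methoxyphenyl)prop-2-enoic acid
Conditions: LiOH·H2O (2 equiv), THF/MeOH/H2O, rt; then 1 M HCl to pH 3, 0 °C
Reagents that add atoms: lithium hydroxide, [Li+].[OH-]
Why: Saponification (acyl–oxygen cleavage by hydroxide), which the donor-stabilised enol ether should survive at room temperature, with a brief cold acidification so that the enol ether is not hydrolysed.

**Step 7**
Reactants: 9 (E)-3-methoxy-2-(4-methoxyphenyl)prop-2-enoic acid
Product: 10 (E)-1-(imidazol-1-yl)-3-methoxy-2-(4-methoxyphenyl)prop-2-en-1-one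
Conditions: CDI (1.05 equiv), CH2Cl2, rt; quick cold-water wash, dry, use at once
Reagents that add atoms: 1,1'-carbonyldiimidazole (CDI), O=C(n1ccnc1)n1ccnc1
Why: Carboxylic acid activation with CDI, which gives the acyl imidazole with loss of carbon dioxide and imidazole; the acid has no α-hydrogen, so no ketene can form, and the freed imidazole is washed out so that its N–H cannot quench the enolate of step 8.

**Step 8**
Reactants: 5 2-methoxy-3-(3-methylbut-2-enyloxy)cyclohex-2-en-1-one; 10 (E)-1-(imidazol-1-yl)-3-methoxy-2-(4-methoxyphenyl)prop-2-en-1-one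
Product: 13 8-methoxy-3-(4-methoxyphenyl)-7-(3-methylbut-2-enyloxy)-5,6-dihydro-4H-chromen-4-one, via lithium enolate 11 (not isolated), via acyclic diketone 12 (not isolated)
Conditions: LiN(iPr)2 (LDA, 2.1 equiv, commercial solution), THF, −78 °C; then 10 (1.0 equiv), −78 → 0 °C; then AcOH (5 equiv), rt
Reagents that add atoms: none
Why: LDA at −78 °C removes the kinetically most accessible α′ proton (C6 of 5, the future C4a) to give the cross-conjugated enolate 11, whose carbon attacks the acyl imidazole carbonyl; collapse of the tetrahedral adduct expels imidazolide and forms C4–C4a, and the second equivalent of base holds the product as the lithium diketonate of 12 so that no 11 is lost to proton transfer. On the acetic acid quench 12 enolises toward the ring carbonyl, and this enol oxygen adds to the β-methoxy enone carbon with loss of methanol (6-endo-trig oxa-Michael addition followed by β-elimination), forming O1–C2 and the 4-pyranone ring. The closest known reaction types are the Claisen-type C-acylation of vinylogous ester α′ enolates with acyl imidazoles and the closure of 2-(alkoxymethylene) 1,3-diketones to 4-pyranones, as in isoflavone formation from alkoxymethylene deoxybenzoins. No stereocentre is created, because the C6 centre of 12 is enolisable and becomes sp2 and the E geometry of the enol ether is erased in the addition–elimination. The step needs α′ over γ deprotonation, C- over O-acylation and carbonyl over β-carbon attack on 10; these should be secured by irreversible deprotonation at −78 °C, by the tightly ion-paired lithium enolate in THF, and by the much higher electrophilicity of the imidazolide carbonyl compared with the donor-substituted, aryl-flanked β-carbon. Acetic acid is used instead of a mineral acid so that the prenyl dienol ether at C7 is neither hydrolysed nor ionised.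

**Step 9**
Reactants: 13 8-methoxy-3-(4-methoxyphenyl)-7-(3-methylbut-2-enyloxy)-5,6-dihydro-4H-chromen-4-one
Product: 14 8-methoxy-3-(4-methoxyphenyl)-7-(3-methylbut-2-enyloxy)-4H-chromen-4-one (target)
Conditions: DDQ (1.05 equiv), anhydrous CH2Cl2, 0 °C
Reagents that add atoms: none
Why: Quinone dehydrogenation, in which DDQ abstracts hydride from the allylic C5/C6 methylene of the cyclohexa-1,3-diene and the oxygen-stabilised cation loses the neighbouring proton to make ring A aromatic, while one equivalent at 0 °C without water should spare the prenyl ether and stay far below the temperature of a Claisen shift.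

**Compound list**
1 | cyclohexane-1,3-dione | O=C1CCCC(=O)C1 | starting material
2 | 2-diazocyclohexane-1,3-dione | [N-]=[N+]=C1C(=O)CCCC1=O | intermediate
3 | 3-hydroxy-2-methoxycyclohex-2-en-1-one (enol of 2-methoxycyclohexane-1,3-dione) | COC1=C(O)CCCC1=O | intermediate
4 | 3-methylbut-2-en-1-ol | CC(C)=CCO | starting material
5 | 2-methoxy-3-(3-methylbut-2-enyloxy)cyclohex-2-en-1-one | COC1=C(OCC=C(C)C)CCCC1=O | intermediate
6 | methyl (4-methoxyphenyl)acetate | COC(=O)Cc1ccc(OC)cc1 | starting material
7 | methyl (Z)-3-hydroxy-2-(4-methoxyphenyl)prop-2-enoate | O/C=C(\C(=O)OC)c1ccc(OC)cc1 | intermediate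
8 | methyl (E)-3-methoxy-2-(4-methoxyphenyl)prop-2-enoate | CO/C=C(/C(=O)OC)c1ccc(OC)cc1 | intermediate
9 | (E)-3-methoxy-2-(4-methoxyphenyl)prop-2-enoic acid | CO/C=C(/C(=O)O)c1ccc(OC)cc1 | intermediate
10 | (E)-1-(imidazol-1-yl)-3-methoxy-2-(4-methoxyphenyl)prop-2-en-1-one | CO/C=C(/C(=O)n1ccnc1)c1ccc(OC)cc1 | intermediate
11 | lithium 6-methoxy-5-(3-methylbut-2-enyloxy)cyclohexa-1,5-dien-1-olate (not isolated) | [Li+].[O-]C1=CCCC(OCC=C(C)C)=C1OC | intermediate
12 | 2-methoxy-6-[(E)-3-methoxy-2-(4-methoxyphenyl)prop-2-enoyl]-3-(3-methylbut-2-enyloxy)cyclohex-2-en-1-one (racemic at C6, not isolated) | CO/C=C(/C(=O)C1CCC(OCC=C(C)C)=C(OC)C1=O)c1ccc(OC)cc1 | intermediate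
13 | 8-methoxy-3-(4-methoxyphenyl)-7-(3-methylbut-2-enyloxy)-5,6-dihydro-4H-chromen-4-one | COc1ccc(cc1)C1=COC2=C(CCC(OCC=C(C)C)=C2OC)C1=O | intermediate
14 | 8-methoxy-3-(4-methoxyphenyl)-7-(3-methylbut-2-enyloxy)-4H-chromen-4-one | COc1ccc(-c2coc3c(OC)c(OCC=C(C)C)ccc3c2=O)cc1 | target

**Step count**
Total: 9 steps. Longest linear sequence: 6 steps (steps 4, 5, 6, 7, 8, 9 from 6); the other branch is 5 steps (steps 1, 2, 3, 8, 9 from 1).

**Steps most likely to fail**

Step 8 (key step). The enolate may attack the β-methoxy carbon of 10 instead of the carbonyl (addition–elimination leading toward a 2-pyranone), O-acylation may compete, proton transfer from 12 or from residual imidazole may stall conversion, or ring closure may be slow. The fallback builds C4–C4a and C2 separately, sets out from 5 and comes back at 13. Enolate 11 is made from 5 as before and added to (4-methoxyphenyl)acetaldehyde at −78 °C (acetic acid quench) to give the aldol 6-[1-hydroxy-2-(4-methoxyphenyl)ethyl]-2-methoxy-3-(3-methylbut-2-enyloxy)cyclohex-2-en-1-one F1 as a diastereomer mixture. Dess–Martin periodinane in CH2Cl2 should oxidise it to the diketone 2-methoxy-6-[(4-methoxyphenyl)acetyl]-3-(3-methylbut-2-enyloxy)cyclohex-2-en-1-one F2. N,N-Dimethylformamide dimethyl acetal in toluene at 60 °C should condense at the benzylic methylene to the enaminone 6-[(E)-3-(dimethylamino)-2-(4-methoxyphenyl)prop-2-enoyl]-2-methoxy-3-(3-methylbut-2-enyloxy)cyclohex-2-en-1-one F3, which closes with acetic acid to 13 with loss of dimethylamine.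

Step 9. The quinone may cleave or abstract hydride from the prenyl ether, may add to the diene as a dienophile, or the prenyl group may shift from O7 to C8 by a [3,3] rearrangement if the mixture warms. The fallback puts the prenyl group on last, sets out from 13 and comes back at 14. 1 M HCl in THF at rt should hydrolyse the C7 enol ether of 13 to 7-hydroxy-8-methoxy-3-(4-methoxyphenyl)-5,6-dihydro-4H-chromen-4-one F4 (the enol of the 4,7-dione). With no sensitive group left, DDQ in 1,4-dioxane at 80 °C should dehydrogenate it to the phenol 7-hydroxy-8-methoxy-3-(4-methoxyphenyl)-4H-chromen-4-one F5. 1-Bromo-3-methylbut-2-ene and K2CO3 in acetone then alkylate the phenol to 14.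

Step 3. Allylic transposition (SN2′ attack giving the 1,1-dimethylallyl ether) and C-alkylation at C2 of the ambident dione may compete with O-alkylation. The fallback reverses the roles of the partners, sets out from 3 and comes back at 5. Oxalyl chloride with catalytic DMF in CH2Cl2 converts 3 into the vinylogous acid chloride 3-chloro-2-methoxycyclohex-2-en-1-one F6. Sodium 3-methylbut-2-en-1-olate F7, made from 4 and NaH in THF at 0 °C, then displaces chloride by addition–elimination to give 5.

**Further compounds**
F1 | step 8 | 6-[1-hydroxy-2-(4-methoxyphenyl)ethyl]-2-methoxy-3-(3-methylbut-2-enyloxy)cyclohex-2-en-1-one (diastereomer mixture, racemic) | COC1=C(OCC=C(C)C)CCC(C(O)Cc2ccc(OC)cc2)C1=O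
F2 | step 8 | 2-methoxy-6-[(4-methoxyphenyl)acetyl]-3-(3-methylbut-2-enyloxy)cyclohex-2-en-1-one | COC1=C(OCC=C(C)C)CCC(C(=O)Cc2ccc(OC)cc2)C1=O
F3 | step 8 | 6-[(E)-3-(dimethylamino)-2-(4-methoxyphenyl)prop-2-enoyl]-2-methoxy-3-(3-methylbut-2-enyloxy)cyclohex-2-en-1-one | CN(C)/C=C(/C(=O)C1CCC(OCC=C(C)C)=C(OC)C1=O)c1ccc(OC)cc1
F4 | step 9 | 7-hydroxy-8-methoxy-3-(4-methoxyphenyl)-5,6-dihydro-4H-chromen-4-one | COc1ccc(cc1)C1=COC2=C(CCC(O)=C2OC)C1=O
F5 | step 9 | 7-hydroxy-8-methoxy-3-(4-methoxyphenyl)-4H-chromen-4-one | COc1ccc(-c2coc3c(OC)c(O)ccc3c2=O)cc1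
F6 | step 3 | 3-chloro-2-methoxycyclohex-2-en-1-one | COC1=C(Cl)CCCC1=O
F7 | step 3 | sodium 3-methylbut-2-en-1-olate | [Na+].[O-]CC=C(C)C
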